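**Retrosynthetic overview**

1. Rings: A = cyclopentane bearing C(CH3)(CO2H); B = central cyclopentane; C = cyclopentenone; D = dihydropyran; E = nine-membered ring; F = cyclobutane. Order of ring formation: C (bought), E and F (bought in the terpene), B, D, A.
2. Ring A (last): the bond between its quaternary carbon and a flanking CH2 is made by 5-exo-tet alkylation of an ester enolate with a primary iodide on the finished B–F pentacycle.
3. Enabling feature: in ring A the carbon bearing CH3 and CO2H lies between two CH2 groups that sit cis on the two CH atoms shared with ring B. A propionate unit on one arm and a leaving group on the other (either way round, either ester epimer) therefore converge on one planar enolate. The fold of rings A/B beside the angular CH3 of the B/C fusion decides the enolate face.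
4. Ring D: oxa-Diels–Alder union of the α-methylene-1,2-dione (ring C diosphenol + CH2O) with the trans alkene of (+)-β-caryophyllene.
5. Ring B and both arms: iodine-atom-transfer addition–cyclisation of methyl 2-iodopropanoate onto cis-2-allyl-3-methyl-3-vinylcyclopentanone. That diene comes from 3-methylcyclopentenone by enantioselective conjugate vinylation/allylation.

Key step: step 7

Assumption: the terpene half of the target has the (1S,9R) configuration, that of (+)-β-caryophyllene, the mirror image of the clove-oil terpene. This enantiomer (a fermentation product of (+)-caryophyllene synthases) is taken as a purchasable starting material.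

**Step 1**
Reactants: 1 3-methylcyclopent-2-en-1-one; 2 vinylmagnesium bromide; 3 allyl iodide
Product: 5 (2R,3S)-2-allyl-3-methyl-3-vinylcyclopentan-1-one, via aluminium enolate 4 (not isolated)
Conditions: i-Bu2AlCl + 2, Et2O, 0 °C; 1, Cu(OTf)2 (5 mol %), chiral sulfonate-bearing NHC ligand (from its imidazolinium salt, 5 mol %), THF, −30 °C; then MeLi, 3, DMPU, −78 to 0 °C; C-2 epimers equilibrated with DBU, cis (allyl/vinyl) epimer collected
Reagents that add atoms: vinylmagnesium bromide (2) C=C[Mg]Br; allyl iodide (3) C=CCI
Why: NHC–copper-catalysed enantioselective conjugate addition of an alkenylaluminium reagent sets the quaternary centre under ligand control and leaves a regiodefined aluminium enolate that, as its lithium ate complex, undergoes enolate C-allylation at C-2, whose configuration is correctable because the epimers interconvert with base, so the cis epimer is collected and the other recycled.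

**Step 2**
Reactants: 6 methyl 2-bromopropanoate
Product: 7 methyl 2-iodopropanoate
Conditions: NaI, acetone, rt, dark
Reagents that add atoms: sodium iodide [Na+].[I-]
Why: Finkelstein halide exchange, driven by precipitation of the sodium bromide; the racemic centre is later planarised.

**Step 3**
Reactants: 5 (2R,3S)-2-allyl-3-methyl-3-vinylcyclopentan-1-one; 7 methyl 2-iodopropanoate
Product: 8 cis-fused bicyclic iodo ester (methyl 3-[4-(iodomethyl)-3a-methyl-1-oxooctahydropentalen-5-yl]-2-methylpropanoate; CH2I, ester arm and angular CH3 all on the convex face; both epimers at the ester α-carbon)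
Conditions: 7 (2 equiv), (Bu3Sn)2 (10 mol %), benzene, sunlamp, 80 °C
Reagents that add atoms: methyl 2-iodopropanoate (7) CC(I)C(=O)OC
Why: Iodine-atom-transfer radical addition–cyclisation (Kharasch type): the electrophilic ester radical adds to the terminal CH2 of the allyl group, the 5-hexenyl radical closes ring B 5-exo-trig through a chair-like transition state that puts the two new arms cis to each other and on the convex face beside the angular CH3, and the primary radical abstracts iodine from 7; addition at the vinyl terminus would only exchange the two arms, which is harmless for step 7.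

**Step 4**
Reactants: 8 cis-fused bicyclic iodo ester
Product: 10 α-hydroxy ketone (2-hydroxy derivative of 8), via lithium enolate 9 (not isolated)
Conditions: LiN(SiMe3)2 (1.05 equiv), THF, −78 °C; 2-(benzenesulfonyl)-3-phenyloxaziridine, −78 °C; AcOH
Reagents that add atoms: 2-(benzenesulfonyl)-3-phenyloxaziridine O=S(=O)(N1OC1c1ccccc1)c1ccccc1
Why: Kinetic deprotonation at the only unhindered ketone α-CH2 (the other α-carbon is a hindered ring-fusion CH, the ester α-H is less acidic) followed by electrophilic enolate hydroxylation with an N-sulfonyloxaziridine; the carbinol configuration is irrelevant because it is oxidised next.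

**Step 5**
Reactants: 10 α-hydroxy ketone
Product: 11 diosphenol (2-hydroxy-enone tautomer of the ring C 1,2-diketone)
Conditions: IBX, DMSO, rt
Reagents that add atoms: none
Why: IBX oxidation of an α-hydroxy ketone to the 1,2-diketone, which enolises to the diosphenol; no stereocentre is touched.

**Step 6**
Reactants: 11 diosphenol; 12 formaldehyde (as paraformaldehyde); 13 (+)-β-caryophyllene, (1S,4E,9R)-4,11,11-trimethyl-8-methylidenebicyclo[7.2.0]undec-4-ene
Product: 15 pentacyclic iodo ester (rings B–F), via alpha-methylene dione 14 (not isolated)
Conditions: 12 (3 equiv), 13 (2 equiv), i-Pr2NEt (20 mol %), 4 Å MS, toluene, 100 °C, sealed tube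
Reagents that add atoms: formaldehyde (12) C=O; (+)-β-caryophyllene (13) C=C1CC/C=C(\C)CC[C@H]2[C@H]1CC2(C)C
Why: Domino Knoevenagel-type condensation/oxa-Diels–Alder reaction: the enol carbon of 11 condenses with formaldehyde (the other α-carbon is tertiary and cannot dehydrate) to oxadiene 14, which is trapped with inverse electron demand only by the strained trans alkene of 13, suprafacially on its exposed outer face (the face that is also epoxidised) with oxygen going to the methyl-bearing carbon, so both new stereocentres follow from the chirality of the terpene.

**Step 7**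
Reactants: 15 pentacyclic iodo ester
Product: 17 sterhirsutin D methyl ester, via dipotassium bis-enolate 16 (not isolated)
Conditions: KN(SiMe3)2 (2.3 equiv), THF/DMPU, −78 to 0 °C; AcOH
Reagents that add atoms: none
Why: The first equivalent of KN(SiMe3)2 turns the ring C ketone into its ring-fusion enolate, which masks it, the second deprotonates the ester arm, and the ester enolate carbon displaces iodide from the CH2I arm in an intramolecular SN2 reaction. The closest known reaction type is the cycloalkylation of ω-halo ester enolates to 1-alkylcyclopentanecarboxylates. Ring A closes in the 5-exo-tet mode and can only become cis-fused because both arms already stand cis on the convex face of ring B. The new quaternary centre is set by the fold of the emerging A/B diquinane: the extended, potassium-solvated C(OK)(OMe) end of the planar enolate should turn to the open convex side and the compact CH3 into the concave pocket beside the angular CH3, so CO2Me ends cis to the two ring-fusion hydrogens, and both α-epimers of 15 converge because they give the same enolate. The step needs C-alkylation in preference to loss of HI and to O-alkylation, which the five-membered transition state, the soft primary iodide and the low temperature secure, while no other electrophile lies within reach of either enolate (only four-membered rings could form). The exocyclic alkene of ring E, the enol ether of ring D and the cyclobutane are inert to the base, and protonation on quench restores the only accessible cis B/C fusion.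

**Step 8**
Reactants: 17 sterhirsutin D methyl ester
Product: 18 sterhirsutin D
Conditions: LiOH (excess), THF/MeOH/H2O, 65 °C; then 1 M HCl
Reagents that add atoms: lithium hydroxide [Li+].[OH-]
Why: Saponification (BAc2) of the hindered methyl ester; the α-carbon is quaternary and the only base-labile centre, the ring-fusion CH beside the ketone, can only return to the cis fusion.

**Compound list**

1 | 3-methylcyclopent-2-en-1-one | CC1=CC(=O)CC1 | starting material
2 | vinylmagnesium bromide | C=C[Mg]Br | starting material
3 | allyl iodide | C=CCI | starting material
4 | diisobutylaluminium (S)-3-methyl-3-vinylcyclopent-1-en-1-olate | C1CC(O[Al](CC(C)C)CC(C)C)=C[C@@]1(C=C)C | intermediate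
5 | (2R,3S)-2-allyl-3-methyl-3-vinylcyclopentan-1-one | C1CC(=O)[C@H](CC=C)[C@@]1(C=C)C | intermediate
6 | methyl 2-bromopropanoate (racemic) | CC(Br)C(=O)OC | starting material
7 | methyl 2-iodopropanoate (racemic) | CC(I)C(=O)OC | intermediate
8 | cis-fused bicyclic iodo ester (rings B, C; epimers at the ester α-carbon) | C1CC(=O)[C@@H]2C[C@@H](CC(C)C(=O)OC)[C@@H](CI)[C@]12C | intermediate
9 | lithium enolate of 8 (towards the free CH2) | C1C=C([O-])[C@@H]2C[C@@H](CC(C)C(=O)OC)[C@@H](CI)[C@]12C.[Li+] | intermediate
10 | α-hydroxy ketone (carbinol epimers) | C1C(O)C(=O)[C@@H]2C[C@@H](CC(C)C(=O)OC)[C@@H](CI)[C@]12C | intermediate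
11 | diosphenol | C1=C(O)C(=O)[C@@H]2C[C@@H](CC(C)C(=O)OC)[C@@H](CI)[C@]12C | intermediate
12 | formaldehyde (paraformaldehyde) | C=O | starting material
13 | (+)-β-caryophyllene (1S,4E,9R) | C=C1CC/C=C(\C)CC[C@H]2[C@H]1CC2(C)C | starting material
14 | α-methylene-1,2-dione (oxadiene) | C=C1C(=O)C(=O)[C@@H]2C[C@@H](CC(C)C(=O)OC)[C@@H](CI)[C@]12C | intermediate
15 | pentacyclic iodo ester (rings B–F) | C=C1CC[C@@H]2CC3=C(O[C@@]2(C)CC[C@H]2[C@H]1CC2(C)C)C(=O)[C@@H]1C[C@@H](CC(C)C(=O)OC)[C@@H](CI)[C@]31C | intermediate
16 | dipotassium bis-enolate of 15 | C=C1CC[C@@H]2CC3=C(O[C@@]2(C)CC[C@H]2[C@H]1CC2(C)C)C([O-])=C1C[C@@H](CC(C)=C([O-])OC)[C@@H](CI)[C@]31C.[K+].[K+] | intermediate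
17 | sterhirsutin D methyl ester | C=C1CC[C@@H]2CC3=C(O[C@@]2(C)CC[C@H]2[C@H]1CC2(C)C)C(=O)[C@@H]1C[C@H]2C[C@](C)(C(=O)OC)C[C@H]2[C@]31C | intermediate
18 | sterhirsutin D | C=C1CC[C@@H]2CC3=C(O[C@@]2(C)CC[C@H]2[C@H]1CC2(C)C)C(=O)[C@@H]1C[C@H]2C[C@](C)(C(=O)O)C[C@H]2[C@]31C | target

Total step count: 8. Longest linear sequence: 7 (steps 1, 3, 4, 5, 6, 7, 8).

**Steps most likely to fail**

Step 7. The amide base or the enolate may remove HI from the β-branched iodide faster than the ring closes, or the facial bias at the planar enolate carbon may be insufficient. The fallback sets out from 15 and returns at 17. It replaces alkylation by carbonyl addition.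
- The iodide is oxidised with trimethylamine N-oxide (Kornblum-type oxidation) to the pentacyclic aldehyde F1.
- Intramolecular aldol addition of the ester enolate (LiN(i-Pr)2, 2 equiv, −78 °C) closes ring A through a chelated closed transition state to the ring A hydroxy ester F2.
- The secondary alcohol is converted with 1,1'-thiocarbonyldiimidazole into the imidazolylthiocarbonate F3.
- Barton–McCombie deoxygenation (Bu3SnH, AIBN, toluene, 90 °C) gives 17.

Step 6. Hydroxymethylation beside the quaternary carbon may be slow and reversible. The free oxadiene may dimerise before it meets the terpene, or it may add to a less favourable conformer face of the nine-membered ring. The fallback sets out from 11 and returns at 15.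
- A Mannich reaction with dimethylmethyleneammonium iodide (CH2Cl2, rt) gives the isolable Mannich base F4.
- F4 is then heated with 13 in toluene under a nitrogen stream. The oxadiene is released slowly by loss of the amine and is always trapped at low stationary concentration.

Step 1. The unsubstituted vinyl group may transfer with low enantioselectivity. The ate enolate may undergo O-allylation or multiple allylation, and the epimer balance at C-2 may be unfavourable. The fallback sets out from 1 and returns at 5.
- The (1-trimethylsilylvinyl)alane, made from trimethylsilylacetylene and i-Bu2AlH, is added under the same copper catalysis. The enolate is trapped with acetic anhydride as the enol acetate F5.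
- Cleavage with MeLi (2 equiv) and allylation of the lithium enolate with 3 gives the silylvinyl ketone F6.
- Protodesilylation with CF3CO2H followed by base equilibration delivers 5.

**Further compounds**

F1 | step 7 | pentacyclic aldehyde ester | C=C1CC[C@@H]2CC3=C(O[C@@]2(C)CC[C@H]2[C@H]1CC2(C)C)C(=O)[C@@H]1C[C@@H](CC(C)C(=O)OC)[C@@H](C=O)[C@]31C
F2 | step 7 | ring A hydroxy ester (carbinol epimers) | C=C1CC[C@@H]2CC3=C(O[C@@]2(C)CC[C@H]2[C@H]1CC2(C)C)C(=O)[C@@H]1C[C@H]2C[C@](C)(C(=O)OC)C(O)[C@H]2[C@]31C
F3 | step 7 | imidazolylthiocarbonate of F2 | C=C1CC[C@@H]2CC3=C(O[C@@]2(C)CC[C@H]2[C@H]1CC2(C)C)C(=O)[C@@H]1C[C@H]2C[C@](C)(C(=O)OC)C(OC(=S)n4ccnc4)[C@H]2[C@]31C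
F4 | step 6 | Mannich base of 11 | CN(C)CC1=C(O)C(=O)[C@@H]2C[C@@H](CC(C)C(=O)OC)[C@@H](CI)[C@]12C
F5 | step 1 | 3-methyl-3-(1-trimethylsilylvinyl)cyclopent-1-enyl acetate | C1CC(OC(C)=O)=C[C@@]1(C(=C)[Si](C)(C)C)C
F6 | step 1 | 2-allyl-3-methyl-3-(1-trimethylsilylvinyl)cyclopentanone (C-2 epimers) | C1CC(=O)C(CC=C)[C@@]1(C(=C)[Si](C)(C)C)C
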